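## Retrosynthetic overview

- Ring A is the 2,4-disubstituted furan carrying the acrylic acid, ring B the central 2,4-disubstituted furan, ring C the terminal 3-substituted furan. No ring is built: all three furans are bought and joined in the order C to B, then A to B.
- The strategy rests on the lone stereocentre, a methyl-bearing CH whose CH2 neighbour is bonded to C2 of ring B. This is the 2-methylalkyl-metal pattern left by methylmetalation of a terminal alkene.
- Key disconnection: the C–CH3 bond and the CH2–C2 (ring B) bond, made in one pot from a ring A pent-4-enylfuran, Me3Al under a chiral zirconocene, and a ring B 2-iodofuran (Negishi coupling after Al-to-Zn transfer).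
- The alkene comes from 4-bromo-2-furaldehyde (reduce, silylate, alkyl Negishi). The iodide takes its C2 halogen from a bought 5-bromofuran-3-carboxylate, builds the propyl link to ring C without palladium, and swaps Br for I last, so ring B never has to be iodinated selectively beside the equally electron-rich ring C.
- End game: desilylation, MnO2 oxidation, E-selective Wittig with a stabilised propionate ylide, saponification.

Key step: step 10

Remark on the chemistry: the (+)-antipode of bis(1-neomenthylindenyl)zirconium dichloride is assumed to give (S)-2-methylalkylalanes from unbranched 1-alkenes; the sense is to be checked on the alcohol from an oxidised aliquot, and the (−)-antipode used if it is opposite.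
Remark on the chemistry: methyl 5-bromofuran-3-carboxylate is taken as a catalogue compound (it is otherwise made by brominating methyl furan-3-carboxylate at C5).

## Route

Step 1
Reactants: 1 4-bromofuran-2-carbaldehyde (4-bromo-2-furaldehyde)
Product: 2 (4-bromofuran-2-yl)methanol
Conditions: NaBH4, MeOH, 0 °C
Reagents that add atoms: none
Why: Borohydride reduction of an aromatic aldehyde to the primary alcohol, which leaves the ring bromide untouched.

Step 2
Reactants: 2 (4-bromofuran-2-yl)methanol
Product: 3 [(4-bromofuran-2-yl)methoxy]triisopropylsilane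
Conditions: i-Pr3SiCl, imidazole, DMF, rt
Reagents that add atoms: triisopropylsilyl chloride, CC(C)[Si](Cl)(C(C)C)C(C)C
Why: Imidazole-promoted silylation of a primary alcohol gives a bulky silyl ether that should stay off aluminium and zinc in the later steps.

Step 3
Reactants: 3 [(4-bromofuran-2-yl)methoxy]triisopropylsilane, 4 5-bromopent-1-ene
Product: 6 triisopropyl{[4-(pent-4-en-1-yl)furan-2-yl]methoxy}silane, via pent-4-en-1-ylzinc bromide 5 (not isolated)
Conditions: 4, Zn dust (I2-activated), LiCl, THF, 50 °C; then 3, Pd(OAc)2 (2 mol%), SPhos (4 mol%), THF, rt to 50 °C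
Reagents that add atoms: none
Why: Zinc insertion into the primary bromide followed by Negishi coupling, in which the dialkylbiarylphosphine should promote oxidative addition into the electron-rich beta-bromofuran and let reductive elimination outrun beta-hydride loss, while the silyl ether and terminal alkene are inert to the alkylzinc.

Step 4
Reactants: 7 3-bromofuran
Product: 9 2-(furan-3-yl)ethan-1-ol, via furan-3-yllithium 8 (not isolated)
Conditions: n-BuLi, THF, −78 °C; oxirane, BF3·OEt2, −78 °C; sat. aq NH4Cl
Reagents that add atoms: oxirane, C1CO1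
Why: Bromine–lithium exchange at −78 °C gives the 3-lithiofuran (kept cold so that it does not isomerise to the 2-lithio form), and BF3-assisted epoxide opening by an organolithium adds the two-carbon alcohol.

Step 5
Reactants: 9 2-(furan-3-yl)ethan-1-ol
Product: 10 3-(2-bromoethyl)furan
Conditions: CBr4, PPh3, CH2Cl2, 0 °C
Reagents that add atoms: carbon tetrabromide, BrC(Br)(Br)Br
Why: Appel bromination of a primary alcohol under neutral conditions, which should spare the acid-sensitive furan.

Step 6
Reactants: 11 methyl 5-bromofuran-3-carboxylate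
Product: 12 (5-bromofuran-3-yl)methanol
Conditions: i-Bu2AlH (2.2 equiv), CH2Cl2, −78 to 0 °C; aq potassium sodium tartrate (KNaC4H4O6)
Reagents that add atoms: none
Why: Aluminium hydride reduction of an ester to the primary alcohol, with the alpha-bromofuran inert to i-Bu2AlH at low temperature.

Step 7
Reactants: 12 (5-bromofuran-3-yl)methanol
Product: 13 2-bromo-4-(bromomethyl)furan
Conditions: CBr4, PPh3, CH2Cl2, 0 °C; filtered through silica with pentane and used at once
Reagents that add atoms: carbon tetrabromide, BrC(Br)(Br)Br
Why: Appel bromination gives the benzylic-type bromide without acid, and the ring bromine damps the furan enough for the bromide to be handled briefly.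

Step 8
Reactants: 10 3-(2-bromoethyl)furan, 13 2-bromo-4-(bromomethyl)furan
Product: 15 2-bromo-4-[3-(furan-3-yl)propyl]furan, via [2-(furan-3-yl)ethyl]magnesium bromide 14 (not isolated)
Conditions: 10, Mg, THF, rt; then 13, Li2CuCl4 (3 mol%), THF, −78 to 0 °C
Reagents that add atoms: none
Why: Copper-catalysed (Kochi-type) coupling of a primary alkyl Grignard reagent with a benzylic-type bromide should be fast at low temperature, where the aryl C–Br bond at C2 of ring B neither couples nor exchanges with magnesium.

Step 9
Reactants: 15 2-bromo-4-[3-(furan-3-yl)propyl]furan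
Product: 17 2-iodo-4-[3-(furan-3-yl)propyl]furan, via {4-[3-(furan-3-yl)propyl]furan-2-yl}lithium 16 (not isolated)
Conditions: n-BuLi (1.05 equiv), THF, −78 °C; I2, THF, −78 °C; aq Na2S2O3; kept cold and dark
Reagents that add atoms: iodine, II
Why: Bromine–lithium exchange at the alpha-bromofuran is much faster at −78 °C than deprotonation of ring C, so the lithium, and after the iodine quench the iodine, sits only at C2 of ring B.

Step 10
Reactants: 6 triisopropyl{[4-(pent-4-en-1-yl)furan-2-yl]methoxy}silane, 17 2-iodo-4-[3-(furan-3-yl)propyl]furan, 18 trimethylaluminium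
Product: 21 triisopropyl{[4-((4S)-4-methyl-5-{4-[3-(furan-3-yl)propyl]furan-2-yl}pentyl)furan-2-yl]methoxy}silane, via (S)-2-methylalkyl(dimethyl)alane 19 (not isolated), via (S)-2-methylalkylzinc triflate 20 (not isolated)
Conditions: 6 (1.3 equiv), Me3Al (2.5 equiv), (+)-(NMI)2ZrCl2 [(+)-bis(1-neomenthylindenyl)zirconium dichloride] (5 mol%), methylaluminoxane (MeAlO)n (1 equiv), CH2Cl2, 0 °C to rt; volatiles and excess Me3Al removed in vacuo; Zn(OTf)2 (1.2 equiv), DMF, 70 °C; then 17 (1.0 equiv), PdCl2(DPEphos) (3 mol%), i-Bu2AlH (6 mol%), DMF, rt to 50 °C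
Reagents that add atoms: trimethylaluminium (compound 18, one methyl group), C[Al](C)C
Why: The cationic methylzirconocene formed from the zirconium dichloride, Me3Al and methylaluminoxane inserts the terminal alkene of 6 with methyl going to the internal carbon, and zirconium-to-aluminium exchange releases the primary alane 19 before beta-hydride loss; after the excess Me3Al is pumped off, Zn(OTf)2 in DMF moves the 2-methylalkyl group to zinc (20), which transmetalates to the furylpalladium iodide formed from 17 by oxidative addition to zerovalent palladium, and reductive elimination makes the CH2–C2 (ring B) bond. The closest known reaction type is the zirconium-catalysed asymmetric carboalumination of 1-alkenes followed in the same pot by zinc-assisted Negishi coupling with alkenyl halides, and a 2-iodofuran is an sp2 iodide that should undergo oxidative addition at least as readily. No ring is closed. The one new stereocentre (S) is set by the alkene face that the chiral neomenthylindenyl ligand set exposes, and it is untouched by the coupling because the metal-bearing carbon is the neighbouring CH2. The step needs regioselectivity (secured by the unbranched terminal alkene), face selectivity (secured by the catalyst antipode, although methyl is the least selective alkyl in this family, so the enantiomeric purity of 21 is fixed here and is to be measured on the alcohol from an oxidised aliquot of 19) and transfer of the 2-methylalkyl group in preference to methyl (secured by removing Me3Al and by the zinc triflate protocol). The bulky silyl ether and the three furans carry no group that should react with the alane or the alkylzinc.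

Step 11
Reactants: 21 triisopropyl{[4-((4S)-4-methyl-5-{4-[3-(furan-3-yl)propyl]furan-2-yl}pentyl)furan-2-yl]methoxy}silane
Product: 22 {4-[(4S)-4-methyl-5-{4-[3-(furan-3-yl)propyl]furan-2-yl}pentyl]furan-2-yl}methanol
Conditions: Bu4NF, THF, 0 °C to rt
Reagents that add atoms: none
Why: Fluoride-driven cleavage of the silyl ether frees the furfuryl alcohol without acid, so the three furans and the remote stereocentre are unaffected.

Step 12
Reactants: 22 {4-[(4S)-4-methyl-5-{4-[3-(furan-3-yl)propyl]furan-2-yl}pentyl]furan-2-yl}methanol
Product: 23 4-[(4S)-4-methyl-5-{4-[3-(furan-3-yl)propyl]furan-2-yl}pentyl]furan-2-carbaldehyde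
Conditions: MnO2 (activated, excess), CH2Cl2, rt
Reagents that add atoms: none
Why: Manganese dioxide oxidises the activated furfuryl (benzylic-type) alcohol to the aldehyde and stops there.

Step 13
Reactants: 23 4-[(4S)-4-methyl-5-{4-[3-(furan-3-yl)propyl]furan-2-yl}pentyl]furan-2-carbaldehyde
Product: 24 ethyl (2E)-2-methyl-3-{4-[(4S)-4-methyl-5-{4-[3-(furan-3-yl)propyl]furan-2-yl}pentyl]furan-2-yl}prop-2-enoate
Conditions: Ph3P=C(CH3)CO2Et, toluene, 80 °C
Reagents that add atoms: ethyl 2-(triphenylphosphoranylidene)propanoate, CCOC(=O)C(C)=P(c1ccccc1)(c1ccccc1)c1ccccc1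
Why: Wittig reaction of a stabilised alpha-methyl ylide with an aromatic aldehyde is under thermodynamic control in the oxaphosphetane and should place the furyl group trans to the ester (E).

Step 14
Reactants: 24 ethyl (2E)-2-methyl-3-{4-[(4S)-4-methyl-5-{4-[3-(furan-3-yl)propyl]furan-2-yl}pentyl]furan-2-yl}prop-2-enoate
Product: 25 (2E)-2-methyl-3-{4-[(4S)-4-methyl-5-{4-[3-(furan-3-yl)propyl]furan-2-yl}pentyl]furan-2-yl}prop-2-enoic acid (CNP0088458.1)
Conditions: LiOH, THF/MeOH/H2O, rt to 40 °C; then 1 M HCl to pH 4 at 0 °C
Reagents that add atoms: lithium hydroxide (hydroxide oxygen of the acid), [Li+].[OH-]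
Why: Saponification of the ester by acyl substitution leaves the E-alkene and the remote stereocentre unchanged, and the cold, mild acidification should spare the furans.

## Compound list

1 | 4-bromofuran-2-carbaldehyde | O=Cc1cc(Br)co1 | starting material
2 | (4-bromofuran-2-yl)methanol | OCc1cc(Br)co1 | intermediate
3 | [(4-bromofuran-2-yl)methoxy]triisopropylsilane | CC(C)[Si](OCc1cc(Br)co1)(C(C)C)C(C)C | intermediate
4 | 5-bromopent-1-ene | C=CCCCBr | starting material
5 | pent-4-en-1-ylzinc bromide | C=CCCC[Zn]Br | intermediate
6 | triisopropyl{[4-(pent-4-en-1-yl)furan-2-yl]methoxy}silane | C=CCCCc1coc(CO[Si](C(C)C)(C(C)C)C(C)C)c1 | intermediate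
7 | 3-bromofuran | Brc1ccoc1 | starting material
8 | furan-3-yllithium | [Li]c1ccoc1 | intermediate
9 | 2-(furan-3-yl)ethan-1-ol | OCCc1ccoc1 | intermediate
10 | 3-(2-bromoethyl)furan | BrCCc1ccoc1 | intermediate
11 | methyl 5-bromofuran-3-carboxylate | COC(=O)c1coc(Br)c1 | starting material
12 | (5-bromofuran-3-yl)methanol | OCc1coc(Br)c1 | intermediate
13 | 2-bromo-4-(bromomethyl)furan | BrCc1coc(Br)c1 | intermediate
14 | [2-(furan-3-yl)ethyl]magnesium bromide | Br[Mg]CCc1ccoc1 | intermediate
15 | 2-bromo-4-[3-(furan-3-yl)propyl]furan | Brc1cc(CCCc2ccoc2)co1 | intermediate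
16 | {4-[3-(furan-3-yl)propyl]furan-2-yl}lithium | [Li]c1cc(CCCc2ccoc2)co1 | intermediate
17 | 2-iodo-4-[3-(furan-3-yl)propyl]furan | Ic1cc(CCCc2ccoc2)co1 | intermediate
18 | trimethylaluminium | C[Al](C)C | starting material
19 | dimethyl[(2S)-2-methyl-5-(5-{[(triisopropylsilyl)oxy]methyl}furan-3-yl)pentyl]alane | C[Al](C)C[C@@H](C)CCCc1coc(CO[Si](C(C)C)(C(C)C)C(C)C)c1 | intermediate
20 | [(2S)-2-methyl-5-(5-{[(triisopropylsilyl)oxy]methyl}furan-3-yl)pentyl]zinc trifluoromethanesulfonate | FC(F)(F)S(=O)(=O)O[Zn]C[C@@H](C)CCCc1coc(CO[Si](C(C)C)(C(C)C)C(C)C)c1 | intermediate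
21 | triisopropyl{[4-((4S)-4-methyl-5-{4-[3-(furan-3-yl)propyl]furan-2-yl}pentyl)furan-2-yl]methoxy}silane | CC(C)[Si](OCc1cc(CCC[C@H](C)Cc2cc(CCCc3ccoc3)co2)co1)(C(C)C)C(C)C | intermediate
22 | {4-[(4S)-4-methyl-5-{4-[3-(furan-3-yl)propyl]furan-2-yl}pentyl]furan-2-yl}methanol | OCc1cc(CCC[C@H](C)Cc2cc(CCCc3ccoc3)co2)co1 | intermediate
23 | 4-[(4S)-4-methyl-5-{4-[3-(furan-3-yl)propyl]furan-2-yl}pentyl]furan-2-carbaldehyde | O=Cc1cc(CCC[C@H](C)Cc2cc(CCCc3ccoc3)co2)co1 | intermediate
24 | ethyl (2E)-2-methyl-3-{4-[(4S)-4-methyl-5-{4-[3-(furan-3-yl)propyl]furan-2-yl}pentyl]furan-2-yl}prop-2-enoate | C/C(=C\c1cc(CCC[C@H](C)Cc2cc(CCCc3ccoc3)co2)co1)C(=O)OCC | intermediate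
25 | (2E)-2-methyl-3-{4-[(4S)-4-methyl-5-{4-[3-(furan-3-yl)propyl]furan-2-yl}pentyl]furan-2-yl}prop-2-enoic acid | C/C(=C\c1cc(CCC[C@H](C)Cc2cc(CCCc3ccoc3)co2)co1)C(=O)O | target

## Step count

Total steps: 14. Longest linear sequence: 9 steps (from 3-bromofuran 7 through steps 4, 5, 8, 9, 10, 11, 12, 13, 14; the branch from 11 is equally long).

## Steps most likely to fail

1. Step 10. The methyl transfer may discriminate the alkene faces only moderately, and the enantiomeric purity cannot be raised after the coupling. Methyl rather than the 2-methylalkyl group may also be passed to palladium, consuming 17, and the Lewis-acidic medium may ionise the furfuryl silyl ether.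

   The fallback sets out from 6 and comes back at 21. The same zirconium-catalysed methylalumination is run, but the alane 19 is oxidised with dry O2 to (2S)-2-methyl-5-(5-{[(triisopropylsilyl)oxy]methyl}furan-3-yl)pentan-1-ol F1. Its enantiomeric purity is raised by lipase-catalysed acetylation (Amano PS lipase, vinyl acetate), in which the (S)-enantiomer of a 2-methylalkan-1-ol is expected to be acylated faster. The acetylation is stopped at partial conversion, and (2S)-2-methyl-5-(5-{[(triisopropylsilyl)oxy]methyl}furan-3-yl)pentyl acetate F2 is separated and methanolysed (K2CO3, MeOH) back to F1. The alcohol is converted with I2, PPh3 and imidazole into [(4-((4S)-5-iodo-4-methylpentyl)furan-2-yl)methoxy]triisopropylsilane F3. Zinc dust and LiCl in THF give [(2S)-2-methyl-5-(5-{[(triisopropylsilyl)oxy]methyl}furan-3-yl)pentyl]zinc iodide F4, which is coupled with 17 under Pd(OAc)2 and SPhos (Negishi coupling) to give 21.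

2. Step 8. The labile furylmethyl bromide 13 may decompose or homocouple before it is captured, and the Grignard reagent may exchange with the C2 bromine of ring B.

   The fallback sets out from 12 and 10 and comes back at 15. Alcohol 12 is oxidised with MnO2 to 5-bromofuran-3-carbaldehyde F5. Bromide 10 is heated with PPh3 to give [2-(furan-3-yl)ethyl]triphenylphosphonium bromide F6, which NaN(SiMe3)2 in THF at −78 °C turns into [2-(furan-3-yl)ethylidene]triphenylphosphorane F7. Wittig reaction of F7 with F5 should give 2-bromo-4-[(1Z)-3-(furan-3-yl)prop-1-en-1-yl]furan F8 (mainly Z, the geometry being irrelevant). Diimide reduction (2-nitrobenzenesulfonohydrazide, Et3N, CH2Cl2) saturates the alkene without touching the C–Br bond and gives 15.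

3. Step 4. Furan-3-yllithium may isomerise to the 2-lithio form on local warming, and BF3 may open or oligomerise oxirane before the organolithium does, so that conversion is low and regioisomers appear.

   The fallback sets out from 7 and comes back at 9. Suzuki–Miyaura vinylation of 7 (potassium vinyltrifluoroborate, PdCl2(dppf), Cs2CO3, THF/H2O) gives 3-ethenylfuran F9, which is taken on in solution because it is volatile. Anti-Markovnikov hydroboration with 9-borabicyclo[3.3.1]nonane gives 9-[2-(furan-3-yl)ethyl]-9-borabicyclo[3.3.1]nonane F10, and oxidation with NaOH/H2O2 gives 9.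

Further compounds
F1 | step 10 | (2S)-2-methyl-5-(5-{[(triisopropylsilyl)oxy]methyl}furan-3-yl)pentan-1-ol | OC[C@@H](C)CCCc1coc(CO[Si](C(C)C)(C(C)C)C(C)C)c1
F2 | step 10 | (2S)-2-methyl-5-(5-{[(triisopropylsilyl)oxy]methyl}furan-3-yl)pentyl acetate | CC(=O)OC[C@@H](C)CCCc1coc(CO[Si](C(C)C)(C(C)C)C(C)C)c1
F3 | step 10 | [(4-((4S)-5-iodo-4-methylpentyl)furan-2-yl)methoxy]triisopropylsilane | IC[C@@H](C)CCCc1coc(CO[Si](C(C)C)(C(C)C)C(C)C)c1
F4 | step 10 | [(2S)-2-methyl-5-(5-{[(triisopropylsilyl)oxy]methyl}furan-3-yl)pentyl]zinc iodide | I[Zn]C[C@@H](C)CCCc1coc(CO[Si](C(C)C)(C(C)C)C(C)C)c1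
F5 | step 8 | 5-bromofuran-3-carbaldehyde | O=Cc1coc(Br)c1
F6 | step 8 | [2-(furan-3-yl)ethyl]triphenylphosphonium bromide | [Br-].c1ccc(cc1)[P+](CCc1ccoc1)(c1ccccc1)c1ccccc1
F7 | step 8 | [2-(furan-3-yl)ethylidene]triphenylphosphorane | C(Cc1ccoc1)=P(c1ccccc1)(c1ccccc1)c1ccccc1
F8 | step 8 | 2-bromo-4-[(1Z)-3-(furan-3-yl)prop-1-en-1-yl]furan | Brc1cc(/C=C\Cc2ccoc2)co1
F9 | step 4 | 3-ethenylfuran | C=Cc1ccoc1
F10 | step 4 | 9-[2-(furan-3-yl)ethyl]-9-borabicyclo[3.3.1]nonane | c1occc1CCB1C2CCCC1CCC2
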